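**Retrosynthetic overview**
- Target ⇒ C4–OH acylation ⇒ oxepane closed last by the tertiary C3–OH displacing a C16 triflate on a cladiellin-type triol.
- Cladiellin triol ⇒ carbocyclic eunicellane (cyclohexenone fused to a (2Z,6Z)-cyclodecadiene-4,9-diol): hydroxyl-directed 2,3-epoxidation and transannular C9–OH → C2 epoxide opening close the tetrahydrofuran and set C2/C3, as in the presumed eunicellane → cladiellin oxidation.
- Ten-membered carbocycle ⇒ ring-closing metathesis at C6=C7 of a diene built by Still–Gennari olefination (Z-C2=C3), asymmetric methallylation (C9) and asymmetric allylation (C4).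
- Cyclohexene ⇒ endo Diels–Alder of a 2-silyloxydiene (crotonyl chloride + (S)-3-bromo-2-methylpropanol) with a (5S)-menthyloxybutenolide; this sets C1, C10 and C14, and C15 comes from the chiral pool.
- Ring order: cyclohexene → ten-membered carbocycle → tetrahydrofuran → oxepane.

Assumption: the (+)-menthol-derived (5S)-menthyloxybutenolide used in step 4 is taken as a purchasable reagent (otherwise two steps from furfural and (+)-menthol).

Numbering used in names: target (eunicellane) numbering — C1–C10 are the ten-membered carbocycle, C11–C14 complete the cyclohexene with C1 and C10, C15/C16 are the CH(CH3)/CH2O chain on C14, and methyls sit on C3, C7, C11 and C15. CIP letters are those of each compound as drawn by its SMILES. TBS = tert-butyldimethylsilyl.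

**Step 1**
Reactants: 1 (E)-but-2-enoyl chloride
Product: 2 (E)-N-methoxy-N-methylbut-2-enamide
Conditions: MeNH(OMe)·HCl, pyridine, CH2Cl2, 0 °C
Reagents that add atoms: N,O-dimethylhydroxylamine hydrochloride, CNOC.Cl
Why: N-acylation of the hydroxylamine by the acid chloride (Weinreb amide formation); no stereocentre is formed.

**Step 2**
Reactants: 3 (S)-3-bromo-2-methylpropan-1-ol; 2 (E)-N-methoxy-N-methylbut-2-enamide
Product: 5 (2E,6R)-7-hydroxy-6-methylhept-2-en-4-one, via alkoxide Grignard reagent 4 (not isolated)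
Conditions: i-PrMgCl (1.0 equiv), THF, −20 °C; Mg, 45 °C; then 2, 0 °C; aq. NH4Cl
Reagents that add atoms: none
Why: Deprotonation and magnesium insertion give a Normant-type alkoxide Grignard reagent whose addition to the Weinreb amide stops at the chelated tetrahedral adduct (Weinreb ketone synthesis), so the stereocentre of 3 is carried unchanged into C15.

**Step 3**
Reactants: 5 (2E,6R)-7-hydroxy-6-methylhept-2-en-4-one
Product: 6 (2R,3Z,5E)-1,4-bis(TBS-oxy)-2-methylhepta-3,5-diene
Conditions: TBSOTf (2.5 equiv), Et3N, CH2Cl2, −78 → 0 °C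
Reagents that add atoms: tert-butyldimethylsilyl trifluoromethanesulfonate, CC(C)(C)[Si](C)(C)OS(=O)(=O)C(F)(F)F
Why: Soft enolisation (silyl triflate/amine) silylates the alcohol and the α′-position of the enone, giving the cross-conjugated 2-silyloxydiene as the (Z)-enol ether, which puts the C15 chain "outside" on the diene terminus.

**Step 4**
Reactants: 6 (2R,3Z,5E)-1,4-bis(TBS-oxy)-2-methylhepta-3,5-diene; 7 (5S)-5-[(1S,2R,5S)-menthyloxy]furan-2(5H)-one
Product: 8 cis-fused lactone acetal Diels–Alder adduct (1S,2S,10R,11R,14R,15R)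
Conditions: toluene, BHT (cat.), 120 °C, sealed tube
Reagents that add atoms: none
Why: Normal-demand Diels–Alder reaction in which the 2-silyloxy group directs C14 to the butenolide β-carbon, the diene adds anti to the menthyloxy group and endo, so C1, C10, C14 (and C11) are set all-cis with absolute control from the acetal carbon of 7.

**Step 5**
Reactants: 8 cis-fused lactone acetal Diels–Alder adduct
Product: 10 cis-formyl Weinreb amide (1S,10R,11R,14R,15R), via menthyl hemiacetal 9 (not isolated)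
Conditions: MeNH(OMe)·HCl, i-PrMgCl, THF, −20 °C; aq. NH4Cl
Reagents that add atoms: N,O-dimethylhydroxylamine hydrochloride, CNOC.Cl
Why: Weinreb aminolysis of the lactone by the chloromagnesium amide opens the pseudo-ester and the menthyl hemiacetal collapses to the aldehyde on work-up, which differentiates C9 (amide) from C2 (aldehyde) without touching the ring stereocentres.

**Step 6**
Reactants: 10 cis-formyl Weinreb amide
Product: 11 (2Z)-enoate Weinreb amide (1S,10R,11R,14S,15R)
Conditions: (CF3CH2O)2P(O)CH(CH3)CO2CH3, KN(SiMe3)2, 18-crown-6, THF, −78 °C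
Reagents that add atoms: methyl 2-[bis(2,2,2-trifluoroethoxy)phosphoryl]propanoate, COC(=O)C(C)P(=O)(OCC(F)(F)F)OCC(F)(F)F
Why: Still–Gennari olefination, in which the electron-poor phosphonate eliminates from the kinetic adduct to give the (Z)-trisubstituted enoate, placing C1 and C4 cis across C2=C3 as the medium ring needs.

**Step 7**
Reactants: 11 (2Z)-enoate Weinreb amide
Product: 12 (2Z)-hydroxy aldehyde (1S,10R,11R,14S,15R)
Conditions: i-Bu2AlH (5 equiv), CH2Cl2, −78 °C; aq. potassium sodium tartrate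
Reagents that add atoms: none
Why: Hydride reduction with i-Bu2AlH takes the Weinreb amide only to the aldehyde (stable chelated aluminium hemiaminal) and the enoate by 1,2-reduction to the (Z)-allylic alcohol, while both silyl groups are inert.

**Step 8**
Reactants: 12 (2Z)-hydroxy aldehyde
Product: 13 C9 methallyl carbinol diol (1R,2Z,9S,10R,11S,14S,15R)
Conditions: (−)-Ipc2BOMe, CH2=C(CH3)CH2MgCl, Et2O, −78 °C; then 12, −78 °C; then HOCH2CH2NH2
Reagents that add atoms: 2-methylallylmagnesium chloride, CC(=C)C[Mg]Cl (transferred through the allylborane made from it)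
Why: Brown asymmetric methallylboration through a chair Zimmerman–Traxler transition state, in which the borane from (−)-Ipc2BOMe attacks the Si face of the α-branched aldehyde and sets C9 as S under reagent control.

**Step 9**
Reactants: 13 C9 methallyl carbinol diol
Product: 14 enone diol (1R,2Z,9S,10S,14S,15R)
Conditions: Pd(OAc)2 (1.2 equiv), MeCN, 23 °C
Reagents that add atoms: none
Why: Saegusa–Ito oxidation, in which the regiodefined silyl enol ether gives a palladium enolate that loses H-11 by β-hydride elimination; the 11-en-13-one is unveiled only now that C9 is a carbinol, so C10 was never doubly activated.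

**Step 10**
Reactants: 14 enone diol
Product: 15 (2Z)-enal (1R,2Z,9S,10S,14S,15R)
Conditions: MnO2, CH2Cl2, 23 °C
Reagents that add atoms: none
Why: Allylic oxidation with MnO2 converts only the primary allylic alcohol (not the homoallylic C9 carbinol) and is neutral enough to keep the (Z)-enal geometry.

**Step 11**
Reactants: 15 (2Z)-enal
Product: 16 diene diol (1R,2Z,4R,9S,10S,14S,15R)
Conditions: (+)-Ipc2BOMe, CH2=CHCH2MgBr, Et2O, −78 °C; then 15, −78 °C; then HOCH2CH2NH2
Reagents that add atoms: allylmagnesium bromide, C=CC[Mg]Br (transferred through the allylborane made from it)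
Why: Brown asymmetric allylboration, in which the borane from (+)-Ipc2BOMe adds to the Re face of the enal through a chair transition state and sets C4 as R under reagent control, chemoselectively over the hindered enone carbonyl.

**Step 12**
Reactants: 16 diene diol
Product: 17 carbocyclic (2Z,6Z)-eunicellatrienone diol (1R,4R,9S,10S,14S,15R)
Conditions: second-generation Grubbs catalyst (H2IMes)(PCy3)Cl2Ru=CHPh (10 mol %), CH2Cl2 (1 mM), 40 °C
Reagents that add atoms: none
Why: Ring-closing olefin metathesis between the terminal and the 1,1-disubstituted alkene closes the ten-membered carbocycle, and ring strain under the reversible conditions favours the (Z)-trisubstituted C6=C7 bond.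

**Step 13**
Reactants: 17 carbocyclic (2Z,6Z)-eunicellatrienone diol
Product: 20 cladiellin-type triol (1R,2S,3S,4R,6Z,9S,10S,14R,15R), via epoxy alcohol 18 (not isolated), via silyl ether 19 (not isolated)
Conditions: VO(acac)2 (5 mol %), t-BuOOH, CH2Cl2, 0 °C; then CSA (20 mol %), 23 °C; then MeOH
Reagents that add atoms: tert-butyl hydroperoxide, CC(C)(C)OO
Why: Proposed new method: vanadium-catalysed hydroxyl-directed epoxidation delivers oxygen to the outer face of the Z C2=C3 bond syn to the C4 hydroxyl (threo, enforced by A1,3 strain from the cis C1 substituent), and the C9 hydroxyl held across the ten-membered ring then opens the protonated epoxide at C2 from the inner face with inversion (5-exo, preferred over 6-endo attack at C3 because the adjacent C4 oxygen disfavours charge there), which forms the tetrahydrofuran and sets C2 and C3 as in the presumed eunicellane → cladiellin step; the closest known reaction type is the acid-catalysed 5-exo epoxy-alcohol cyclisation of polyether synthesis, here run transannularly, and CSA/MeOH finally cleaves the primary silyl ether.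

**Step 14**
Reactants: 20 cladiellin-type triol
Product: 22 oxepane alcohol (4-O-debutanoyl target), via primary triflate 21 (not isolated)
Conditions: Tf2O (1.05 equiv), 2,6-lutidine, CH2Cl2, −78 → 0 °C
Reagents that add atoms: none
Why: Selective triflation of the only primary alcohol followed by intramolecular Williamson-type displacement by the tertiary C3 hydroxyl (7-exo-tet) closes the oxepane without change at any stereocentre.

**Step 15**
Reactants: 22 oxepane alcohol
Product: 23 target butanoate (1R,2S,3S,4R,6Z,9S,10S,14R,15R)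
Conditions: (n-PrCO)2O, DMAP (cat.), pyridine, 23 °C
Reagents that add atoms: butanoic anhydride, CCCC(=O)OC(=O)CCC
Why: DMAP-catalysed acylation esterifies the only remaining hydroxyl (secondary, C4) with retention of configuration.

**Compound list**

1 | (E)-but-2-enoyl chloride (crotonyl chloride) | C/C=C/C(Cl)=O | starting material
2 | (E)-N-methoxy-N-methylbut-2-enamide | C/C=C/C(=O)N(C)OC | intermediate
3 | (S)-3-bromo-2-methylpropan-1-ol | BrC[C@@H](C)CO | starting material
4 | [(2S)-3-(chloromagnesiooxy)-2-methylpropyl]magnesium bromide (alkoxide Grignard reagent) | Br[Mg]C[C@@H](C)CO[Mg]Cl | intermediate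
5 | (2E,6R)-7-hydroxy-6-methylhept-2-en-4-one | C/C=C/C(=O)C[C@@H](C)CO | intermediate
6 | (2R,3Z,5E)-1,4-bis[(tert-butyldimethylsilyl)oxy]-2-methylhepta-3,5-diene | C/C=C/C(O[Si](C)(C)C(C)(C)C)=C/[C@@H](C)CO[Si](C)(C)C(C)(C)C | intermediate
7 | (5S)-5-{[(1S,2R,5S)-5-methyl-2-(propan-2-yl)cyclohexyl]oxy}furan-2(5H)-one | O=C1O[C@H](O[C@H]2C[C@@H](C)CC[C@@H]2C(C)C)C=C1 | starting material
8 | Diels–Alder adduct: γ-lactone (C9 carbonyl, C2 acetal carrying (1S,2R,5S)-menthyloxy) cis-fused to a cyclohexene with C12=C13(OTBS), 11-CH3 and 14-CH(CH3)CH2OTBS; (1S,2S,10R,11R,14R,15R), H-1/H-10/H-11/H-14 all cis | O=C1O[C@H](O[C@H]3C[C@@H](C)CC[C@@H]3C(C)C)[C@H]2[C@@H]([C@@H](C)CO[Si](C)(C)C(C)(C)C)C(O[Si](C)(C)C(C)(C)C)=C[C@@H](C)[C@@H]12 | intermediate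
9 | ring-opened menthyl hemiacetal: C2 = CH(OH)(O-menthyl), C9 = C(=O)N(OMe)Me; (1S,2R,10R,11R,14R,15R) | O[C@H](O[C@H]2C[C@@H](C)CC[C@@H]2C(C)C)[C@H]1[C@@H]([C@@H](C)CO[Si](C)(C)C(C)(C)C)C(O[Si](C)(C)C(C)(C)C)=C[C@@H](C)[C@H]1C(=O)N(C)OC | intermediate
10 | cis-formyl Weinreb amide: cyclohexene with 1-CHO (C2), 10-C(=O)N(OMe)Me (C9), 11-CH3, C12=C13(OTBS), 14-CH(CH3)CH2OTBS; (1S,10R,11R,14R,15R) | O=C[C@H]1[C@@H]([C@@H](C)CO[Si](C)(C)C(C)(C)C)C(O[Si](C)(C)C(C)(C)C)=C[C@@H](C)[C@H]1C(=O)N(C)OC | intermediate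
11 | (2Z)-enoate: C1–CH=C(CH3)–CO2CH3 (ester carbon = C4), otherwise as 10; (1S,2Z,10R,11R,14S,15R) | C/C(=C/[C@H]1[C@@H]([C@@H](C)CO[Si](C)(C)C(C)(C)C)C(O[Si](C)(C)C(C)(C)C)=C[C@@H](C)[C@H]1C(=O)N(C)OC)C(=O)OC | intermediate
12 | (2Z)-hydroxy aldehyde: C4H2OH allylic alcohol, C9 aldehyde; (1S,2Z,10R,11R,14S,15R) | C/C(=C/[C@H]1[C@@H]([C@@H](C)CO[Si](C)(C)C(C)(C)C)C(O[Si](C)(C)C(C)(C)C)=C[C@@H](C)[C@H]1C=O)CO | intermediate
13 | methallyl carbinol diol: C9(OH)–CH2C(CH3)=CH2, C4H2OH, silyl enol ether retained; (1R,2Z,9S,10R,11S,14S,15R) | C/C(=C/[C@H]1[C@@H]([C@@H](C)CO[Si](C)(C)C(C)(C)C)C(O[Si](C)(C)C(C)(C)C)=C[C@@H](C)[C@H]1[C@@H](O)CC(C)=C)CO | intermediate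
14 | enone diol: 11-en-13-one, C9(OH)-methallyl, C4H2OH, 16-OTBS; (1R,2Z,9S,10S,14S,15R) | C/C(=C/[C@H]1[C@@H]([C@@H](C)CO[Si](C)(C)C(C)(C)C)C(=O)C=C(C)[C@H]1[C@@H](O)CC(C)=C)CO | intermediate
15 | (2Z)-enal: C4 aldehyde, otherwise as 14; (1R,2Z,9S,10S,14S,15R) | C/C(=C/[C@H]1[C@@H]([C@@H](C)CO[Si](C)(C)C(C)(C)C)C(=O)C=C(C)[C@H]1[C@@H](O)CC(C)=C)C=O | intermediate
16 | diene diol: C4(OH)-allyl and C9(OH)-methallyl on the cyclohexenone; (1R,2Z,4R,9S,10S,14S,15R) | C/C(=C/[C@H]1[C@@H]([C@@H](C)CO[Si](C)(C)C(C)(C)C)C(=O)C=C(C)[C@H]1[C@@H](O)CC(C)=C)[C@H](O)CC=C | intermediate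
17 | carbocyclic eunicellane: (2Z,6Z)-4,9-dihydroxy-16-(TBS-oxy)eunicella-2,6,11-trien-13-one; (1R,4R,9S,10S,14S,15R) | C/C1=C/[C@H]2[C@@H]([C@@H](C)CO[Si](C)(C)C(C)(C)C)C(=O)C=C(C)[C@H]2[C@@H](O)C/C(C)=C\C[C@H]1O | intermediate
18 | 2,3-epoxide of 17 (oxygen threo to the C4 hydroxyl); (1R,2R,3S,4R,6Z,9S,10S,14R,15R) | O[C@@H]1C/C=C(/C)C[C@H](O)[C@@H]2C(C)=CC(=O)[C@H]([C@@H](C)CO[Si](C)(C)C(C)(C)C)[C@@H]2[C@H]3O[C@@]13C | intermediate
19 | 16-O-TBS ether of 20 (2,9-ether bridge closed, 3,4-diol); (1R,2S,3S,4R,6Z,9S,10S,14R,15R) | O[C@@H]1C/C=C(/C)C[C@@H]2O[C@H]([C@@]1(C)O)[C@@H]3[C@H]2C(C)=CC(=O)[C@@H]3[C@@H](C)CO[Si](C)(C)C(C)(C)C | intermediate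
20 | cladiellin-type triol: 2,9-epoxy-3,4,16-trihydroxyeunicella-6,11-dien-13-one; (1R,2S,3S,4R,6Z,9S,10S,14R,15R) | O[C@@H]1C/C=C(/C)C[C@@H]2O[C@H]([C@@]1(C)O)[C@@H]3[C@H]2C(C)=CC(=O)[C@@H]3[C@@H](C)CO | intermediate
21 | 16-O-trifluoromethanesulfonate of 20 | O[C@@H]1C/C=C(/C)C[C@@H]2O[C@H]([C@@]1(C)O)[C@@H]3[C@H]2C(C)=CC(=O)[C@@H]3[C@@H](C)COS(=O)(=O)C(F)(F)F | intermediate
22 | oxepane alcohol (3,16-ether closed, free 4-OH; 4-O-debutanoyl target); (1R,2S,3S,4R,6Z,9S,10S,14R,15R) | O[C@@H]1C/C=C(/C)C[C@@H]2O[C@H]3[C@@H]4[C@H]2C(C)=CC(=O)[C@@H]4[C@@H](C)CO[C@@]13C | intermediate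
23 | target 4-butanoate; (1R,2S,3S,4R,6Z,9S,10S,14R,15R) | CCCC(=O)O[C@@H]1C/C=C(/C)C[C@@H]2O[C@H]3[C@@H]4[C@H]2C(C)=CC(=O)[C@@H]4[C@@H](C)CO[C@@]13C | target

**Totals**
Total step count: 15. Longest linear sequence: 15 (1 → 23; compounds 3 and 7 enter as purchased materials).

**Steps most likely to fail**

Step 12 (ring-closing metathesis to a ten-membered carbocycle with a trisubstituted alkene; risk: oligomers or no closure). Fallback: change the order of ring formation. Set out from 16 and run the epoxidation/5-exo cyclisation on the open-chain diene (VO(acac)2, t-BuOOH; then CSA). Acyclic A1,3 control should give the same threo epoxide, and the C9 hydroxyl opens it at C2 to give the 2,5-cis-tetrahydrofuran diene F1. The two alkene arms are then held cis on the tetrahydrofuran, and metathesis with the second-generation Grubbs catalyst (H2IMes)(PCy3)Cl2Ru=CHPh closes an ether-bridged nine-membered ring instead of a carbocycle. This gives 19, where the route is rejoined (CSA/MeOH to 20).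

Step 13 (epoxidation/transannular cyclisation; risk: 6-endo opening at the tertiary C3, or epoxidation on the inner face). Fallback: put the regiocontrol into the substrate. Set out from 17. MnO2 oxidises the allylic C4 alcohol to the (2Z,6Z)-dienone F2. Nucleophilic epoxidation (t-BuOOH, DBU) of this less hindered enone gives the cis-epoxy ketone F3. C3 is now α to a carbonyl and cannot carry positive charge, so CSA-promoted opening by the C9 hydroxyl can only occur at C2, giving the tetrahydrofuran hydroxy ketone F4. Reduction of the C4 ketone (Zn(BH4)2 under chelation with the C3 hydroxyl, or Me4NBH(OAc)3 if the other face is needed) returns to 19.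

Step 14 (oxepane closure; risk: the C13 carbonyl oxygen captures the primary triflate in a five-membered ring faster than the tertiary alcohol, or the C4 hydroxyl reacts). Fallback: form the C16–O–C3 bond reductively. Set out from 20. TEMPO/PhI(OAc)2 oxidises only the primary alcohol to the 16-aldehyde F5, which closes on the C3 hydroxyl as the seven-membered lactol. Et3SiH/BF3·OEt2 (−78 °C) reduces the derived oxocarbenium ion and gives 22.

**Further compounds**

F1 | step 12 | 2,5-cis-tetrahydrofuran diene: 2,9-ether closed, C3(OH)(CH3)–C4(OH)–allyl and C9–methallyl arms, 16-OTBS, 11-en-13-one; stereocentres as in 19 | C=CC[C@@H](O)[C@](C)(O)[C@H]1O[C@@H](CC(C)=C)[C@@H]2C(C)=CC(=O)[C@H]([C@@H](C)CO[Si](C)(C)C(C)(C)C)[C@H]12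
F2 | step 13 | (2Z,6Z)-dienone: 4-ketone of 17 | C/C1=C/[C@H]2[C@@H]([C@@H](C)CO[Si](C)(C)C(C)(C)C)C(=O)C=C(C)[C@H]2[C@@H](O)C/C(C)=C\CC1=O
F3 | step 13 | cis-2,3-epoxy-4-ketone (4-ketone of 18) | O=C1C/C=C(/C)C[C@H](O)[C@@H]2C(C)=CC(=O)[C@H]([C@@H](C)CO[Si](C)(C)C(C)(C)C)[C@@H]2[C@H]3O[C@@]13C
F4 | step 13 | tetrahydrofuran 3-hydroxy-4-ketone (4-ketone of 19) | O=C1C/C=C(/C)C[C@@H]2O[C@H]([C@@]1(C)O)[C@@H]3[C@H]2C(C)=CC(=O)[C@@H]3[C@@H](C)CO[Si](C)(C)C(C)(C)C
F5 | step 14 | 16-aldehyde of 20 (open form of the C3–O–C16 lactol) | O[C@@H]1C/C=C(/C)C[C@@H]2O[C@H]([C@@]1(C)O)[C@@H]3[C@H]2C(C)=CC(=O)[C@@H]3[C@@H](C)C=O
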